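Both earlier runs slow down.

| flask | electrophile | nucleophile | free base | remark | time |
|---|---|---|---|---|---|
| elm | 0.25 M | 0.325 M | 0.037 M | run made earlier |  |
| maple | 0.25 M | 0.325 M | 0.056 M | run made earlier |  |
| flask | 0.25 M | 0.325 M | 0.0750 M |  | 50 min |

| run | time / min | electrophile / % | target / % |
|---|---|---|---|
| elm | 2.50 | 56 | 7 |
| elm | 6.00 | 41 | 3 |
| elm | 12.0 | 29 | 2 |
| elm | 30.0 | 24 | 0 |
| maple | 2.50 | 58 | 2 |
| maple | 6.00 | 39 | 2 |
| maple | 12.0 | 27 | 4 |
| maple | 30.0 | 21 | 1 |

(scatter of a reading: 2 percentage points)

- what was read earlier has a scatter of 2 percentage points, one standard deviation
- the earlier runs do not show how much of nucleophile is bound; that part of a forecast is a guess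

1. part of the electrophile that has reacted at 50 min
2. share of the unused nucleophile that is free and not bound as protonated nucleophile, at 50 min

Suppose each turnover of electrophile with nucleophile sets free one acid, taken first by the free base and then by a further nucleophile. Past the base, a turnover then costs 2 nucleophiles, and this reckoning sets a limit s near which the electrophile's use slows, the nucleophile and free base charged over 2 electrophile charges: 72.4% in elm, 76.2% in maple, and 80.0% in the new flask, the stall limit.

At 30.0 min, elm has used 76.0% and maple 79.0%. These gaps of 3.6 percentage points and 2.8 points above s average 3.2 points, with a scatter of 2 points on each reading. Averaged over both runs, the electrophile's loss slowed from 0.00500 M/min to 7.64 × 10⁻⁴ M/min. One more fall in that ratio gives an estimated pace of 1.17 × 10⁻⁴ M/min, which is reckoned to add 0.93 points by 50 min. This reckoning therefore commits the flask to 84.1% reacted.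

The weak link is the free nucleophile, which the runs do not show. The first readings, taken against the charged nucleophile, give a rate constant k, as a reading with their scatter, of 0.692 /M/min. The estimated pace over the electrophile left is a pseudo-first-order constant, and dividing it by k gives an estimate of 0.00425 M free nucleophile in the new flask, which is 3.71% of the unused nucleophile.

The forecast says 81% and 10%, a conversion lower than this reckoning's and a free share higher than its, with the conversion on the ground that “each further turnover costs two nucleophiles”.

The flask gives 82.8% and 4.19%: the forecast's conversion is within the margin, and its free share is 5.8 points too high. In the new flask at 50.0 min, free nucleophile stands at 1.52% of its charge beside 0.113 M protonated nucleophile, and the conversion lies 2.8 points above s.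

    target → over-reaction product (k = 1.30 /min)
    electrophile + nucleophile → acid set free + target (k = 1.00 /M/min)
    nucleophile + acid set free ⇌ protonated nucleophile, settled at all times (K = 1200 /M)
    acid set free + free base ⇌ salt of the base, settled at all times (K = 5.10 × 10⁵ /M)

In a second flask, like this one but with 0.13 M nucleophile, s is 41.0%, and adding the read gap gives 44.2% reacted. The computed result there is 44.4%.

Readings and results come from a simulation with constants of no real substance; scatter was added.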